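**Retrosynthetic overview**

- Feature: ring A, the acyl-bearing benzene ring, is a 2-substituted resorcinol monomethyl ether. C1' carries the ketone carbon, C2' the OH, C6' the OMe, and C3', C4', C5' are three adjacent CH. Ring B (the 4-hydroxyphenyl ring) is bought.
- Endgame: target ⇐ benzyl-protected ketone ⇐ benzylic alcohol ⇐ silyl-protected phenol (hydrogenolysis, MnO2 oxidation, desilylation).
- Key disconnection: ring A is cut at C1'–C2' and C5'–C6' (C2'–C3' is re-formed in the same cascade). This gives cyclobutenone (C2' to C5' and the phenol oxygen) and a 1-methoxyalkyne (C1', C6', OMe, with the future ketone carbon as a silyl-protected carbinol).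
- Ynol ether ⇐ 9-(4-benzyloxyphenyl)nonanal + lithium methoxyacetylide (from chloroacetaldehyde dimethyl acetal), then silylation. The aldehyde ⇐ B-alkyl Suzuki coupling of non-8-en-1-ol with 1-(benzyloxy)-4-bromobenzene, then oxidation.
- Cyclobutenone ⇐ 3-oxocyclobutanecarboxylic acid (bromodecarboxylation, HBr elimination). Ring A is the only ring formed, in step 7.

Key step: step 7

Remark on the chemistry: the target is achiral. The one stereocentre carried through the route (the carbinol carbon made in step 3) is racemic and is erased by the oxidation in step 9.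

Step 1
Reactants: 1 non-8-en-1-ol; 2 1-(benzyloxy)-4-bromobenzene
Product: 4 9-[4-(benzyloxy)phenyl]nonan-1-ol, via B-alkyl borane 3 (not isolated)
Conditions: 9-BBN (2.2 equiv), THF, 0 °C to rt; then 2, PdCl2(dppf) (3 mol %), 3 M aq K3PO4, THF/DMF, 60 °C
Reagents that add atoms: none
Why: 9-BBN hydroborates the terminal alkene at the terminal carbon and the primary B-alkyl group then couples with the aryl bromide in a B-alkyl Suzuki–Miyaura reaction; the second equivalent of 9-BBN is taken up by the free O–H as an O-borinate that aqueous base hydrolyses again, and the benzyl ether is inert.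

Step 2
Reactants: 4 9-[4-(benzyloxy)phenyl]nonan-1-ol
Product: 5 9-[4-(benzyloxy)phenyl]nonanal
Conditions: TEMPO (10 mol %), PhI(OAc)2 (1.1 equiv), CH2Cl2, rt
Reagents that add atoms: none
Why: TEMPO-catalysed oxoammonium oxidation with PhI(OAc)2 as terminal oxidant should stop at the aldehyde in dry CH2Cl2 and leave the benzyl aryl ether untouched.

Step 3
Reactants: 6 chloroacetaldehyde dimethyl acetal; 5 9-[4-(benzyloxy)phenyl]nonanal
Product: 8 racemic 11-[4-(benzyloxy)phenyl]-1-methoxyundec-1-yn-3-ol, via lithium methoxyacetylide 7 (not isolated)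
Conditions: 6 (1.5 equiv), LiNEt2 (4.5 equiv, from n-BuLi and Et2NH), THF, 0 °C; then 5, −78 °C; H2O quench, basic work-up, Et3N-deactivated silica
Reagents that add atoms: none
Why: Three equivalents of LiNEt2 per acetal effect two eliminations (loss of methoxide and of chloride) and a deprotonation to give the acetylide 7 (Arens-type ynol ether synthesis), which adds 1,2 to the aldehyde; the carbinol centre is set without control, which is acceptable because this carbon becomes the ketone.

Step 4
Reactants: 8 racemic 11-[4-(benzyloxy)phenyl]-1-methoxyundec-1-yn-3-ol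
Product: 9 racemic 11-[4-(benzyloxy)phenyl]-3-[(tert-butyldimethylsilyl)oxy]-1-methoxyundec-1-yne
Conditions: TBSCl (1.3 equiv), imidazole (2.5 equiv), DMF, 0 °C to rt
Reagents that add atoms: tert-butyldimethylsilyl chloride, CC(C)(C)[Si](C)(C)Cl
Why: Corey silylation of a secondary alcohol under basic conditions avoids the acid that would trigger Meyer–Schuster rearrangement of the γ-hydroxy ynol ether to an enoate.

Step 5
Reactants: 10 3-oxocyclobutanecarboxylic acid
Product: 11 3-bromocyclobutanone
Conditions: HgO (red), Br2, MgSO4, CH2Cl2, reflux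
Reagents that add atoms: bromine, BrBr
Why: Cristol–Firth variant of the Hunsdiecker reaction, a radical bromodecarboxylation that replaces CO2H by Br at the secondary carbon and is established for this acid.

Step 6
Reactants: 11 3-bromocyclobutanone
Product: 12 cyclobutenone
Conditions: n-Bu3N (2 equiv), neat, rt, product distilled at reduced pressure into a −78 °C trap and kept as a cold toluene solution
Reagents that add atoms: none
Why: The bromide sits β to the carbonyl, so the tertiary amine removes HBr by E1cB elimination, and the volatile enone distils away from the high-boiling amine and its salt.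

Step 7
Reactants: 12 cyclobutenone; 9 racemic 11-[4-(benzyloxy)phenyl]-3-[(tert-butyldimethylsilyl)oxy]-1-methoxyundec-1-yne
Product: 17 racemic 2-{9-[4-(benzyloxy)phenyl]-1-[(tert-butyldimethylsilyl)oxy]nonyl}-3-methoxyphenol, via vinylketene 13 (not isolated), via vinylcyclobutenone adduct 14 (not isolated), via dienylketene 15 (not isolated), via cyclohexadienone tautomer 16 (not isolated)
Conditions: 12 (1.5 equiv, two portions), toluene, sealed tube, 80 °C then 110 °C
Reagents that add atoms: none
Why: Heating opens cyclobutenone 12 by 4π electrocyclic cleavage of its C1–C4 bond to vinylketene 13, whose ketene C=C adds [2+2] to ynol ether 9 to give the 4-vinylcyclobutenone 14; 14 reopens (4π) to dienylketene 15, which closes by thermal 6π electrocyclisation to cyclohexadienone 16 and tautomerises to phenol 17. The closest known reaction type is the Danheiser benzannulation of cyclobutenones with 1-alkoxyalkynes, applied here to parent cyclobutenone and a methyl ynol ether, which has no β-hydrogen on the O-alkyl group and so cannot fragment by retro-ene loss of an alkene at these temperatures. The one ring formed, benzene ring A, is closed by the disrotatory 6π electrocyclisation (bond C2'–C3'), after the [2+2] step has made the two new skeletal bonds C1'–C2' and C5'–C6'. No stereocentre is created in 17: the ring stereocentre of 14 is erased on reopening, and the silyloxy carbon, racemic from step 3, is a spectator. The step needs regiocontrol in the [2+2] addition, and the polarisation of the ynol ether supplies it: the alkyne carbon β to oxygen, which carries the side chain, is the nucleophilic end and bonds to the electrophilic ketene carbonyl carbon, so the phenol carbon, the side-chain carbon and the methoxy carbon end up contiguous. Carrying the future ketone as its silyl ether keeps the alkyne electron-rich enough for this addition.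

Step 8
Reactants: 17 racemic 2-{9-[4-(benzyloxy)phenyl]-1-[(tert-butyldimethylsilyl)oxy]nonyl}-3-methoxyphenol
Product: 18 racemic 2-{9-[4-(benzyloxy)phenyl]-1-hydroxynonyl}-3-methoxyphenol
Conditions: Bu4NF (2.5 equiv), AcOH (2.5 equiv), THF, 0 °C to rt
Reagents that add atoms: none
Why: Fluoride-induced cleavage of the silyl ether, buffered with acetic acid so that the acid- and base-sensitive o-hydroxybenzylic alcohol is formed under near-neutral conditions.

Step 9
Reactants: 18 racemic 2-{9-[4-(benzyloxy)phenyl]-1-hydroxynonyl}-3-methoxyphenol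
Product: 19 9-[4-(benzyloxy)phenyl]-1-(2-hydroxy-6-methoxyphenyl)nonan-1-one
Conditions: activated MnO2 (15 equiv), CH2Cl2, rt
Reagents that add atoms: none
Why: Activated MnO2 oxidises benzylic alcohols selectively, as in the oxidation of salicyl alcohols to o-hydroxyaryl carbonyl compounds, and the ketone formed is stabilised by the hydrogen bond from the ortho hydroxyl.

Step 10
Reactants: 19 9-[4-(benzyloxy)phenyl]-1-(2-hydroxy-6-methoxyphenyl)nonan-1-one
Product: 20 1-(2-hydroxy-6-methoxyphenyl)-9-(4-hydroxyphenyl)nonan-1-one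
Conditions: H2 (1 atm), 10% Pd/C, EtOAc, rt
Reagents that add atoms: none
Why: Hydrogenolysis of the benzyl aryl ether over Pd/C should be fast in a neutral solvent, whereas the hindered, hydrogen-bonded 2,6-dioxygenated aryl ketone is reduced only slowly, so the reaction is stopped once the benzyl ether is consumed.

**Compound list**

1 | non-8-en-1-ol | C=CCCCCCCCO | starting material
2 | 1-(benzyloxy)-4-bromobenzene | Brc1ccc(OCc2ccccc2)cc1 | starting material
3 | 9-{9-[(9-borabicyclo[3.3.1]nonan-9-yl)oxy]nonyl}-9-borabicyclo[3.3.1]nonane | C1CCC2CCCC1B2CCCCCCCCCOB1C2CCCC1CCC2 | intermediate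
4 | 9-[4-(benzyloxy)phenyl]nonan-1-ol | OCCCCCCCCCc1ccc(OCc2ccccc2)cc1 | intermediate
5 | 9-[4-(benzyloxy)phenyl]nonanal | O=CCCCCCCCCc1ccc(OCc2ccccc2)cc1 | intermediate
6 | chloroacetaldehyde dimethyl acetal | COC(CCl)OC | starting material
7 | lithium methoxyacetylide | [Li]C#COC | intermediate
8 | racemic 11-[4-(benzyloxy)phenyl]-1-methoxyundec-1-yn-3-ol | COC#CC(O)CCCCCCCCc1ccc(OCc2ccccc2)cc1 | intermediate
9 | racemic 11-[4-(benzyloxy)phenyl]-3-[(tert-butyldimethylsilyl)oxy]-1-methoxyundec-1-yne | COC#CC(O[Si](C)(C)C(C)(C)C)CCCCCCCCc1ccc(OCc2ccccc2)cc1 | intermediate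
10 | 3-oxocyclobutanecarboxylic acid | O=C1CC(C(=O)O)C1 | starting material
11 | 3-bromocyclobutanone | O=C1CC(Br)C1 | intermediate
12 | cyclobutenone | O=C1C=CC1 | intermediate
13 | vinylketene (buta-1,3-dien-1-one) | C=CC=C=O | intermediate
14 | 2-{9-[4-(benzyloxy)phenyl]-1-[(tert-butyldimethylsilyl)oxy]nonyl}-3-methoxy-4-vinylcyclobut-2-en-1-one (diastereomer mixture) | C=CC1C(OC)=C(C(O[Si](C)(C)C(C)(C)C)CCCCCCCCc2ccc(OCc3ccccc3)cc2)C1=O | intermediate
15 | (3E)-2-{9-[4-(benzyloxy)phenyl]-1-[(tert-butyldimethylsilyl)oxy]nonyl}-3-methoxyhexa-1,3,5-trien-1-one (vinyl cis to the ketene carbon) | C=C/C=C(/OC)C(=C=O)C(O[Si](C)(C)C(C)(C)C)CCCCCCCCc1ccc(OCc2ccccc2)cc1 | intermediate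
16 | 2-{9-[4-(benzyloxy)phenyl]-1-[(tert-butyldimethylsilyl)oxy]nonyl}-3-methoxycyclohexa-2,4-dien-1-one | O=C1CC=CC(OC)=C1C(O[Si](C)(C)C(C)(C)C)CCCCCCCCc1ccc(OCc2ccccc2)cc1 | intermediate
17 | racemic 2-{9-[4-(benzyloxy)phenyl]-1-[(tert-butyldimethylsilyl)oxy]nonyl}-3-methoxyphenol | COc1cccc(O)c1C(O[Si](C)(C)C(C)(C)C)CCCCCCCCc1ccc(OCc2ccccc2)cc1 | intermediate
18 | racemic 2-{9-[4-(benzyloxy)phenyl]-1-hydroxynonyl}-3-methoxyphenol | COc1cccc(O)c1C(O)CCCCCCCCc1ccc(OCc2ccccc2)cc1 | intermediate
19 | 9-[4-(benzyloxy)phenyl]-1-(2-hydroxy-6-methoxyphenyl)nonan-1-one | COc1cccc(O)c1C(=O)CCCCCCCCc1ccc(OCc2ccccc2)cc1 | intermediate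
20 | 1-(2-hydroxy-6-methoxyphenyl)-9-(4-hydroxyphenyl)nonan-1-one | COc1cccc(O)c1C(=O)CCCCCCCCc1ccc(O)cc1 | target

**Step count**

Total steps: 10. Longest linear sequence: 8 steps (1, 2, 3, 4, 7, 8, 9, 10). The cyclobutenone branch (steps 5 and 6) joins at step 7.

**Steps most likely to fail**

Step 7 (benzannulation).
- What may go wrong: oligomerisation of cyclobutenone and of the vinylketene may outrun the [2+2] capture by the hindered, inductively deactivated ynol ether. Excess ketene may also acylate the product phenol.
- Fallback: sets out from aldehyde 5 and comes back at ketone 19. Ring A is bought instead of built.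
- 3-Methoxyphenol is treated with MOMCl and i-Pr2NEt to give 1-methoxy-3-(methoxymethoxy)benzene F1.
- n-BuLi in THF at 0 °C metalates the position between the two oxygens (directed ortho-metalation) to give 2-lithio-1-methoxy-3-(methoxymethoxy)benzene F2.
- F2 adds to 5 to give racemic 9-[4-(benzyloxy)phenyl]-1-[2-methoxy-6-(methoxymethoxy)phenyl]nonan-1-ol F3.
- Dess–Martin oxidation gives 9-[4-(benzyloxy)phenyl]-1-[2-methoxy-6-(methoxymethoxy)phenyl]nonan-1-one F4, and HCl in methanol removes the methoxymethyl group to give 19.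

Step 6 (cyclobutenone).
- What may go wrong: loss of the volatile enone during distillation, conjugate addition of the amine, and polymerisation on storage.
- Fallback: sets out from ynol ether 9 and comes back at phenol 17. The vinylketene 13 is generated without cyclobutenone.
- Methyl vinyl ketone is deprotonated with LiN(SiMe3)2 at −78 °C and acylated with 2,2,2-trifluoroethyl trifluoroacetate to give 1,1,1-trifluorohex-5-ene-2,4-dione F5.
- Crude F5 undergoes detrifluoroacetylative diazo transfer (MsN3, Et3N, H2O, MeCN) to give 1-diazobut-3-en-2-one F6.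
- Irradiation of F6 with 9 in CH2Cl2 at about 300 nm, where the aryl ethers of 9 absorb little, brings about photochemical Wolff rearrangement to 13. Capture by 9 and brief heating at 80 °C should complete the cascade through 14, 15 and 16 to 17.

Step 9 (MnO2 oxidation).
- What may go wrong: slow oxidation of a carbinol that is flanked by two ortho substituents and twisted out of conjugation, with competing oxidation of the electron-rich free phenol ring.
- Fallback: sets out from phenol 17 and comes back at target 20. The phenol is masked before the oxidation.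
- BnBr and K2CO3 in DMF give racemic 1-(benzyloxy)-2-{9-[4-(benzyloxy)phenyl]-1-[(tert-butyldimethylsilyl)oxy]nonyl}-3-methoxybenzene F7.
- Bu4NF in THF gives racemic 1-[2-(benzyloxy)-6-methoxyphenyl]-9-[4-(benzyloxy)phenyl]nonan-1-ol F8.
- Dess–Martin periodinane, now on a substrate without a free phenol, gives 1-[2-(benzyloxy)-6-methoxyphenyl]-9-[4-(benzyloxy)phenyl]nonan-1-one F9.
- Hydrogenolysis (H2, Pd/C, EtOAc) removes both benzyl groups to give 20.

**Further compounds**

F1 | step 7 | 1-methoxy-3-(methoxymethoxy)benzene | COCOc1cccc(OC)c1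
F2 | step 7 | 2-lithio-1-methoxy-3-(methoxymethoxy)benzene | COCOc1cccc(OC)c1[Li]
F3 | step 7 | racemic 9-[4-(benzyloxy)phenyl]-1-[2-methoxy-6-(methoxymethoxy)phenyl]nonan-1-ol | COCOc1cccc(OC)c1C(O)CCCCCCCCc1ccc(OCc2ccccc2)cc1
F4 | step 7 | 9-[4-(benzyloxy)phenyl]-1-[2-methoxy-6-(methoxymethoxy)phenyl]nonan-1-one | COCOc1cccc(OC)c1C(=O)CCCCCCCCc1ccc(OCc2ccccc2)cc1
F5 | step 6 | 1,1,1-trifluorohex-5-ene-2,4-dione | C=CC(=O)CC(=O)C(F)(F)F
F6 | step 6 | 1-diazobut-3-en-2-one | C=CC(=O)C=[N+]=[N-]
F7 | step 9 | racemic 1-(benzyloxy)-2-{9-[4-(benzyloxy)phenyl]-1-[(tert-butyldimethylsilyl)oxy]nonyl}-3-methoxybenzene | COc1cccc(OCc2ccccc2)c1C(O[Si](C)(C)C(C)(C)C)CCCCCCCCc1ccc(OCc2ccccc2)cc1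
F8 | step 9 | racemic 1-[2-(benzyloxy)-6-methoxyphenyl]-9-[4-(benzyloxy)phenyl]nonan-1-ol | COc1cccc(OCc2ccccc2)c1C(O)CCCCCCCCc1ccc(OCc2ccccc2)cc1
F9 | step 9 | 1-[2-(benzyloxy)-6-methoxyphenyl]-9-[4-(benzyloxy)phenyl]nonan-1-one | COc1cccc(OCc2ccccc2)c1C(=O)CCCCCCCCc1ccc(OCc2ccccc2)cc1
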